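| flask | Z | X | remark | time | volume of the second phase over the first |
|---|---|---|---|---|---|
| amber | 0.10 M | 1.1 equiv | the very flask that is asked about, followed so far |  |  |
| green | 0.050 M | 1.1 equiv | run made earlier |  |  |
| flask | 0.10 M | 1.10 equiv |  | 10 h | 1.0 |

| run | time / h | E / % | Z / % |
|---|---|---|---|
| amber | 0.667 | 19 | 82 |
| amber | 0.833 | 20 | 75 |
| amber | 1.33 | 29 | 63 |
| amber | 1.50 | 30 | 58 |
| amber | 2.00 | 33 | 47 |
| amber | 3.00 | 31 | 32 |
| green | 0.667 | 15 | 91 |
| green | 0.833 | 12 | 82 |
| green | 1.33 | 21 | 73 |
| green | 2.00 | 21 | 62 |
| green | 3.00 | 24 | 49 |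
| green | 4.00 | 22 | 42 |

(readings scatter by 2 percentage points)

* time up to 10 h at which E stands highest
* the amount of E, in percent of the Z charged, at that time
* the first time at which E reaches 9.8%, in the same percent

- charges count per volume of the first phase; a concentration in a rate is the amount of a species over the volume of its own phase; every rate counts per litre of the first phase
- the numbers in the tables scatter with a standard deviation of 2 percentage points
- the earlier runs hold the two phases in the same ratio of volumes as the flask asked about
- a reading or a percentage of E counts all its forms, free or not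

1. If E was an intermediate, made from Z and lost onward, I could solve each end and join them: early on E rose as Z fell, and at its top making equalled losing, k_Z·Z = k_E·E, with k_Z and k_E the first-order constants of Z and E.

2. So I sought one number, κ = k_E/k_Z, the loss constant of E over that of Z, which also equals Z over E at the top.

3. In the amber run, Z from the second reading to the last gave k_Z = 0.393 h⁻¹. The fall of Z + E after 2.00 h, over mean E, gave k_E = 0.531 h⁻¹, so κ = 1.35.

4. The top height is (κ)^(−κ/(κ−1)), so I expected 31.4% at ln κ/(k_E − k_Z) = 2.18 h.

5. One number was not enough, since κ holds no clock. The first amber reading of Z, with its scatter, also gave a lower constant, 0.298 h⁻¹, so I took the early end from E's straight chord from zero to its first reading: 9.8% near 0.344 h.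

6. The forecast, noting that “The balance Z + E falls steadily”, gave 32% at 2.4 h, later than my top, and 9.8% at 0.31 h, earlier than my chord.

7. The flask stood highest at 32.8% at 2.46 h, and reached 9.8% at 0.412 h, later than the forecast and my chord.

    E ⇌ Q, rate k1*([E] - [Q]/K1) per volume of the first phase (partition coefficient = 0.220, kL = 0.0170 s⁻¹)
    Z + G → E (k = 0.0100 M⁻¹ s⁻¹)
    G ⇌ J (K = 0.450, k = 6.00 × 10⁻⁴ s⁻¹)
    D ⇌ E, rate k4*(cs4 - [E]) while solid is left; crystals form when [E] > cs4 (solubility = 22.0 mM, k = 0.0140 s⁻¹)
    E → L (k = 1.70 × 10⁻⁴ s⁻¹)
    G ⇌ X, rate k6*([G] - [X]/K6) per volume of the first phase (partition coefficient = 2.70, kL = 5.90 × 10⁻⁴ s⁻¹)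

At 2.46 h the flask's Z over E was 1.27, against κ of 1.35. The same windows on the green run gave κ = 2.09, hence a top of 24.3%, and that run's highest value up to its last reading, without the scatter, was 24.6%. In the flask, the half-life of Z by its step to E, 1.8 h at 1.14 h, was longer than that of dissolved E by its first-order step to L, 1.13 h from the constant of that step. That half-life was short against the 10 h allowed, and L held 86.3% of the Z charged at 10.0 h.

The earlier runs and the new flask were generated by integration with made-up constants; scatter was added.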